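**Retrosynthetic overview**
1. Target 20 ⇒ cut the C6–prenyl bond (Pd-catalysed dearomative allylation of ring A) and the lactone C–O bond ⇒ tricyclic lactone 17.
2. 17 ⇒ cut the C8–CH(Ph) bond and the lactone C–O bond (carbene-catalysed annulation with cinnamaldehyde) ⇒ chromanone 15.
3. 15 ⇒ key disconnection at the pyranone O1–C2 bond (asymmetric dehydrative oxa-Michael ring closure, sets C2 and C3) ⇒ aldol 13 ⇒ ketone 11 + acetaldehyde.
4. 11 ⇒ Wittig olefination and enamine/ortho-quinone-methide alkylation ⇒ flopropione-derived sulfone 6 + aldehyde 2.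
5. Ring order: ring A (benzene) is bought; pyranone ring B closes in step 6; lactone ring C closes in step 7 and is opened in step 8, where ring A is dearomatised.

Assumption: tautomers of the enolised triketone 20 and the ring–chain tautomers of lactol 8 are each treated as one compound; 1, 3, 4, 5, 9, 12, 16 and 18 are bought.

**Step 1**
Reactants: 1 2-methylpenta-1,4-diene
Product: 2 5-methylhex-5-enal
Conditions: Rh(acac)(CO)2 (0.2 mol%), bisphosphite ligand BiPhePhos (0.6 mol%), CO/H2 (1:1, 10 bar), toluene, 60 °C
Reagents that add atoms: carbon monoxide, [C-]#[O+]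
Why: Linear-selective rhodium-catalysed hydroformylation adds H/CHO anti-Markovnikov to the monosubstituted alkene only, the 1,1-disubstituted alkene reacting far more slowly; no stereocentre is formed.

**Step 2**
Reactants: 3 flopropione; 4 formaldehyde (as paraformaldehyde); 5 sodium p-toluenesulfinate
Product: 6 1-{2,4,6-trihydroxy-3-[(4-methylbenzenesulfonyl)methyl]phenyl}propan-1-one
Conditions: 4 (1.0 equiv), 5 (1.05 equiv), HCO2H/H2O (1:1), 25 °C
Reagents that add atoms: none
Why: Mannich-type three-component sulfonylmethylation (electrophilic aromatic substitution) at one of the two equivalent ring CH positions; the sulfone precipitates, which limits double substitution; no stereocentre.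

**Step 3**
Reactants: 6 sulfone; 2 5-methylhex-5-enal (2.5 equiv)
Product: 8 1-[(3S)-2,5,7-trihydroxy-3-(3-methylbut-3-en-1-yl)-3,4-dihydro-2H-chromen-6-yl]propan-1-one (lactol), via ortho-quinone methide 7 (not isolated)
Conditions: (R)-2-[diphenyl(trimethylsilyloxy)methyl]pyrrolidine (20 mol%), NaHCO3 (2 equiv), CH2Cl2, 0 °C → rt; aqueous work-up
Reagents that add atoms: none
Why: Enamine catalysis on an ortho-quinone methide (Michael addition/ring closure, formal [4+2]): NaHCO3 releases 7 slowly from 6, and the (E)-enamine of 2 attacks its CH2 from the face not covered by the diphenyl(silyloxy)methyl group, setting the side-chain centre as S (the (S)-catalyst gives R in the analogous nitroalkene Michael addition); excess 2 suppresses methylene-bridged dimers, and the lactol (anomers, closure on either flanking phenol) converges in step 4.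

**Step 4**
Reactants: 8 lactol; 9 isopropyltriphenylphosphonium iodide (5.5 equiv)
Product: 11 1-{2,4,6-trihydroxy-3-[(2S)-5-methyl-2-(2-methylprop-1-en-1-yl)hex-5-en-1-yl]phenyl}propan-1-one, via isopropylidenetriphenylphosphorane 10 (not isolated)
Conditions: 9, KN(SiMe3)2 (5.3 equiv), THF, 0 °C; then 8, 0 °C → rt; aq NH4Cl, then 1 M HCl to pH 4
Reagents that add atoms: none
Why: Wittig olefination of the ring-opened lactol (hydroxy aldehyde) with the non-stabilised ylide installs the 2-methylprop-1-enyl group; excess ylide absorbs the three acidic OH groups, the aryl ketone is inert as its phenoxide (vinylogous carboxylate), and olefination outruns enolisation of the α-branched aldehyde, so the S centre is kept.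

**Step 5**
Reactants: 11 ketone; 12 acetaldehyde (3 equiv)
Product: 13 3-hydroxy-2-methyl-1-{2,4,6-trihydroxy-3-[(2S)-5-methyl-2-(2-methylprop-1-en-1-yl)hex-5-en-1-yl]phenyl}butan-1-one (diastereomer mixture at the two new centres)
Conditions: LiN(SiMe3)2 (4.4 equiv), THF, −78 → −20 °C; 12, −78 °C; AcOH (6 equiv), −78 °C
Reagents that add atoms: none
Why: Aldol addition of the fully deprotonated aryl ethyl ketone (excess lithium amide, as in C-acylations of polyhydroxyacetophenones) to acetaldehyde at −78 °C, where the phenoxide ring carbon does not compete; the two new centres form unselectively and are both reset in step 6.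

**Step 6**
Reactants: 13 aldol
Product: 15 (2R,3S)-5,7-dihydroxy-2,3-dimethyl-6-[(2S)-5-methyl-2-(2-methylprop-1-en-1-yl)hex-5-en-1-yl]-2,3-dihydro-4H-chromen-4-one, via tigloyl ketone 14 (not isolated)
Conditions: 3,3'-bis(2,4,6-triisopropylphenyl)-1,1'-binaphthyl-2,2'-diyl hydrogen phosphate (10 mol%, whichever enantiomer leads to the 2R,3S chromanone), anhydrous MgSO4, toluene, 50 °C
Reagents that add atoms: none
Why: Proposed new method: a stereoconvergent dehydrative oxa-Michael cyclisation in which the chiral phosphoric acid first dehydrates the β-hydroxy ketone through its enol to the (E)-enone 14, then binds 14 bifunctionally (P–OH to the carbonyl, P=O to the free 6-OH, while the 2-OH next to the side chain stays chelated to C=O) so that the less hindered phenol adds 6-endo to one enone face (C–O bond, C2 = R) and the catalyst-bound enol is protonated anti to the new C2 methyl (kinetic cis, C3 = S), all four diastereomers of 13 converging on one chromanone; the closest known reactions are chiral-phosphoric-acid-catalysed intramolecular oxa-Michael additions and the cinchona-alkaloid-catalysed cyclisation of o-tigloylphenols to cis-2,3-dimethylchromanones; the sense of induction must be confirmed on the first run, and both enantiomers of the acid are equally available.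

**Step 7**
Reactants: 15 chromanone; 16 (E)-cinnamaldehyde (1.5 equiv)
Product: 17 tricyclic lactone: chromanone 15 fused at O7/C8 to an (S)-4-phenyl-3,4-dihydro-2H-pyran-2-one ring (lactone C=O on O7; CHPh on C8)
Conditions: (5aS,10bR)-2-mesityl-5a,10b-dihydro-4H,6H-indeno[2,1-b][1,2,4]triazolo[4,3-d][1,4]oxazin-2-ium chloride (10 mol%), 1,4-diazabicyclo[2.2.2]octane (1.0 equiv), 3,3',5,5'-tetra-tert-butyl-4,4'-diphenoquinone (1.2 equiv), toluene, rt
Reagents that add atoms: none
Why: Oxidative N-heterocyclic-carbene catalysis ([3+3] Michael addition/lactonisation): the enal is oxidised to the α,β-unsaturated acyl azolium, the only free ring carbon C8 adds to the Si face of its β-carbon (benzylic centre S, catalyst control), and acyl transfer can only close on O7 because O1 is an ether; the mirror-image triazolium salt is used if a test run gives the benzylic epimer.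

**Step 8**
Reactants: 17 lactone; 18 prenyl acetate (1.3 equiv)
Product: 20 3-[(2R,3S,6S)-4-hydroxy-2,3-dimethyl-6-(3-methylbut-2-en-1-yl)-6-[(2S)-5-methyl-2-(2-methylprop-1-en-1-yl)hex-5-en-1-yl]-5,7-dioxo-3,5,6,7-tetrahydro-2H-chromen-8-yl]-(3S)-3-phenylpropanoic acid, via ring-opened hydroxy acid 19 (not isolated)
Conditions: LiOH·H2O (3.1 equiv), THF/H2O (9:1), 0 °C, 30 min; then 18, Pd2(dba)3·CHCl3 (2.5 mol%, zerovalent palladium), N,N'-(trans-cyclohexane-1,2-diyl)bis[2-(diphenylphosphanyl)benzamide] (7.5 mol%, the enantiomer that delivers the 6S product), 0 °C → rt; then 1 M HCl to pH 3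
Reagents that add atoms: lithium hydroxide, [Li+].[OH-]
Why: Lactone hydrolysis followed by palladium-catalysed asymmetric allylic alkylation with dearomatisation (Tsuji–Trost type): C6, flanked by two phenoxides, attacks the CH2 terminus of the π-prenyl palladium complex (linear prenyl), the chiral ligand pocket selects the ring face (quaternary centre S), and the product is the stable vinylogous acid, so O-prenylation is reversible and C8 (fully substituted) does not compete; the first run shows which ligand enantiomer favours 20 over the C6 epimer.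

**Compound list**
1 | 2-methylpenta-1,4-diene | C=CCC(C)=C | starting material
2 | 5-methylhex-5-enal | C=C(C)CCCC=O | intermediate
3 | flopropione, 1-(2,4,6-trihydroxyphenyl)propan-1-one | CCC(=O)c1c(O)cc(O)cc1O | starting material
4 | formaldehyde (used as paraformaldehyde) | C=O | starting material
5 | sodium p-toluenesulfinate | Cc1ccc(cc1)S(=O)[O-].[Na+] | starting material
6 | 1-{2,4,6-trihydroxy-3-[(4-methylbenzenesulfonyl)methyl]phenyl}propan-1-one | CCC(=O)c1c(O)cc(O)c(CS(=O)(=O)c2ccc(C)cc2)c1O | intermediate
7 | ortho-quinone methide, 3,5-dihydroxy-6-methylidene-2-propanoylcyclohexa-2,4-dien-1-one | CCC(=O)C1=C(O)C=C(O)C(=C)C1=O | intermediate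
8 | 1-[(3S)-2,5,7-trihydroxy-3-(3-methylbut-3-en-1-yl)-3,4-dihydro-2H-chromen-6-yl]propan-1-one (lactol, anomer mixture) | CCC(=O)c1c(O)cc2c(c1O)C[C@H](CCC(C)=C)C(O)O2 | intermediate
9 | isopropyltriphenylphosphonium iodide | CC(C)[P+](c1ccccc1)(c1ccccc1)c1ccccc1.[I-] | starting material
10 | isopropylidenetriphenylphosphorane | CC(C)=P(c1ccccc1)(c1ccccc1)c1ccccc1 | intermediate
11 | 1-{2,4,6-trihydroxy-3-[(2S)-5-methyl-2-(2-methylprop-1-en-1-yl)hex-5-en-1-yl]phenyl}propan-1-one | CCC(=O)c1c(O)cc(O)c(C[C@@H](C=C(C)C)CCC(C)=C)c1O | intermediate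
12 | acetaldehyde | CC=O | starting material
13 | 3-hydroxy-2-methyl-1-{2,4,6-trihydroxy-3-[(2S)-5-methyl-2-(2-methylprop-1-en-1-yl)hex-5-en-1-yl]phenyl}butan-1-one (mixture at C2 and C3 of the butanone chain) | CC(O)C(C)C(=O)c1c(O)cc(O)c(C[C@@H](C=C(C)C)CCC(C)=C)c1O | intermediate
14 | (2E)-2-methyl-1-{2,4,6-trihydroxy-3-[(2S)-5-methyl-2-(2-methylprop-1-en-1-yl)hex-5-en-1-yl]phenyl}but-2-en-1-one (tigloyl ketone) | C/C=C(\C)C(=O)c1c(O)cc(O)c(C[C@@H](C=C(C)C)CCC(C)=C)c1O | intermediate
15 | (2R,3S)-5,7-dihydroxy-2,3-dimethyl-6-[(2S)-5-methyl-2-(2-methylprop-1-en-1-yl)hex-5-en-1-yl]-2,3-dihydro-4H-chromen-4-one | C[C@H]1Oc2cc(O)c(C[C@@H](C=C(C)C)CCC(C)=C)c(O)c2C(=O)[C@H]1C | intermediate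
16 | (E)-cinnamaldehyde | O=C/C=C/c1ccccc1 | starting material
17 | tricyclic lactone: chromanone 15 fused at O7/C8 to an (S)-4-phenyl-3,4-dihydro-2H-pyran-2-one ring | C[C@H]1Oc2c3[C@H](c4ccccc4)CC(=O)Oc3c(C[C@@H](C=C(C)C)CCC(C)=C)c(O)c2C(=O)[C@H]1C | intermediate
18 | prenyl acetate, 3-methylbut-2-en-1-yl acetate | CC(=O)OCC=C(C)C | starting material
19 | (3S)-3-{(2R,3S)-5,7-dihydroxy-2,3-dimethyl-6-[(2S)-5-methyl-2-(2-methylprop-1-en-1-yl)hex-5-en-1-yl]-4-oxo-3,4-dihydro-2H-chromen-8-yl}-3-phenylpropanoic acid | C[C@H]1Oc2c([C@@H](CC(=O)O)c3ccccc3)c(O)c(C[C@@H](C=C(C)C)CCC(C)=C)c(O)c2C(=O)[C@H]1C | intermediate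
20 | 3-[(2R,3S,6S)-4-hydroxy-2,3-dimethyl-6-(3-methylbut-2-en-1-yl)-6-[(2S)-5-methyl-2-(2-methylprop-1-en-1-yl)hex-5-en-1-yl]-5,7-dioxo-3,5,6,7-tetrahydro-2H-chromen-8-yl]-(3S)-3-phenylpropanoic acid | C=C(C)CC[C@H](C=C(C)C)C[C@@]1(CC=C(C)C)C(=O)C2=C(O)[C@@H](C)[C@@H](C)OC2=C([C@@H](CC(=O)O)c2ccccc2)C1=O | target

**Step count and risks**
Total steps: 8. Longest linear sequence: 7 (steps 2 to 8 from flopropione 3; equally step 1 then steps 3 to 8 from diene 1).

Most likely to fail, first: step 6, the new reaction. The phosphoric acid may be too weak to dehydrate 13 before retro-aldol sets in. The 2-OH may compete with the 6-OH, giving the 8-alkyl regioisomer, which would have to be removed by chromatography. The enantio- and cis-selectivity are unproven. The fallback is known chemistry and sets out from 13: catalytic p-toluenesulfonic acid in toluene at 40 °C dehydrates 13 to the tigloyl ketone 14, which is isolated this time. Then (−)-quinine (20 mol%) in chlorobenzene at 15 °C effects the established cinchona-alkaloid-catalysed intramolecular oxa-Michael addition of o-tigloylphenols, which gives cis-(2R,3S)-2,3-dimethylchromanones. This rejoins the route at 15.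

Second: step 8. Face selection at C6 rests on catalyst control over a substrate that already carries four stereocentres, and the allylation is run on a polyanion in wet THF. The fallback drops the catalyst and relies on separation. It sets out from 17: aqueous KOH (3 equiv) opens the lactone, and prenyl bromide at 0 °C alkylates C6 (classical alkylative dearomatisation of acylphloroglucinols in water). Acidification gives 20 together with its C6 epimer, the (6R)-diastereomer of 20 F1. The two are separated by preparative reversed-phase HPLC, rejoining the route at 20.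

Third: step 3. The unsubstituted quinone methide 7 may alkylate the secondary-amine catalyst or the free ring carbon of 6 faster than the catalytic enamine. The fallback replaces the catalytic enamine by a stoichiometric auxiliary enamine and sets out from 2 and 6. Aldehyde 2 is condensed with (R)-2-(methoxymethyl)pyrrolidine (K2CO3, Et2O, 0 °C) to the preformed enamine (2R)-2-(methoxymethyl)-1-[(1E)-5-methylhexa-1,5-dien-1-yl]pyrrolidine F2. Sulfone 6 is then treated with F2 (2.5 equiv) and NaHCO3 in CH2Cl2 at −20 °C, the auxiliary-controlled form of the classical Mannich-base/enamine chroman synthesis. This gives the cyclic N,O-acetal 1-{(3S)-5,7-dihydroxy-2-[(2R)-2-(methoxymethyl)pyrrolidin-1-yl]-3-(3-methylbut-3-en-1-yl)-3,4-dihydro-2H-chromen-6-yl}propan-1-one F3. Aqueous acetic acid hydrolyses F3 to lactol 8, where the route is rejoined.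

**Further compounds**
F0 | step 6 | none | none
F1 | step 8 | (6R)-epimer of 20, 3-[(2R,3S,6R)-4-hydroxy-2,3-dimethyl-6-(3-methylbut-2-en-1-yl)-6-[(2S)-5-methyl-2-(2-methylprop-1-en-1-yl)hex-5-en-1-yl]-5,7-dioxo-3,5,6,7-tetrahydro-2H-chromen-8-yl]-(3S)-3-phenylpropanoic acid | C=C(C)CC[C@H](C=C(C)C)C[C@]1(CC=C(C)C)C(=O)C2=C(O)[C@@H](C)[C@@H](C)OC2=C([C@@H](CC(=O)O)c2ccccc2)C1=O
F2 | step 3 | (2R)-2-(methoxymethyl)-1-[(1E)-5-methylhexa-1,5-dien-1-yl]pyrrolidine | COC[C@H]1CCCN1/C=C/CCC(C)=C
F3 | step 3 | 1-{(3S)-5,7-dihydroxy-2-[(2R)-2-(methoxymethyl)pyrrolidin-1-yl]-3-(3-methylbut-3-en-1-yl)-3,4-dihydro-2H-chromen-6-yl}propan-1-one | CCC(=O)c1c(O)cc2c(c1O)C[C@H](CCC(C)=C)C(N1CCC[C@@H]1COC)O2
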